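(The runs stem from a simulated flask from invented constants; the scatter is artificial.)

Time was the first item. The meeting noted that in the autumn run target fell from 75.2% at 2.08 d to 40.0% at 15.0 d while over-reaction product rose, and that the flask repeats that run with twice its second catalyst.

| flask | substrate | partner | free catalyst | second catalyst | remark | time |
|---|---|---|---|---|---|---|
| midnight | 0.070 M | 0.090 M | 2.5 mM | 0.50 mM | run made earlier |  |
| spring | 0.11 M | 0.090 M | 2.5 mM | 0.50 mM | run made earlier |  |
| autumn | 0.050 M | 0.090 M | 2.5 mM | 0.25 mM | run made earlier |  |
| flask | 0.050 M | 0.0900 M | 2.5 mM | 0.50 mM |  | 15 d |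

| run | time / d | target / % | over-reaction product / % |
|---|---|---|---|
| midnight | 1.25 | 79.0 | 13.9 |
| midnight | 3.00 | 68.3 | 31.8 |
| midnight | 6.00 | 55.4 | 43.1 |
| midnight | 15.0 | 46.6 | 53.0 |
| spring | 4.00 | 51.3 | 27.8 |
| spring | 8.00 | 45.4 | 36.4 |
| spring | 12.0 | 41.7 | 38.6 |
| spring | 15.0 | 40.8 | 39.5 |
| autumn | 2.08 | 75.2 | 22.0 |
| autumn | 5.00 | 54.1 | 41.8 |
| autumn | 10.0 | 43.9 | 54.5 |
| autumn | 15.0 | 40.0 | 57.0 |

(each reading ± 1 percentage point)

- share of target in target plus over-reaction product at 3.0 h
- share of target in target plus over-reaction product at 15 d

- what was read earlier has a scatter of 1 percentage point, one standard deviation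

I proposed carrying one number, the dose: the natural logarithm of the ratio of target plus over-reaction product to target, which treats the loss of target as a pseudo-first-order step whose rate may fall with time. Autumn's last reading gives a dose of 0.886, and taking the same dose for the flask, my first answer was a share of 41.2%.

I then went round once more. Autumn's gap of 2.80% at 2.08 d, the part of the substrate charged that was read as neither target nor over-reaction product, is a reading with its scatter, and it implies a lag of 0.582 d if the approach is exponential. I assumed that the flask halves this lag. The same reading gives an early dose rate of 0.171 d⁻¹, so I put the dose of the flask, whose target I take to form earlier, at 0.936, which means a share of 39.2%. Taking the mean age of target at 3.0 h as half that time, I reckoned 98.9% for the early share.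

The forecast, reasoning that the flask “matches autumn but has twice the second catalyst”, gave 98% (95% to 99.5%) early and 39% (34% to 43%) late. My figures stood slightly above it at both times.

The flask gives 98.9% at 3.0 h and 39.4% at 15 d.

    substrate + free catalyst → free catalyst + open intermediate (k = 65.0 M⁻¹ h⁻¹)
    second catalyst + open intermediate ⇌ catalyst intermediate (K = 34.0 M⁻¹, k = 13000 M⁻¹ h⁻¹)
    partner + catalyst intermediate → second catalyst + target (k = 280 M⁻¹ h⁻¹)
    free catalyst + target → spent catalyst A (k = 0.120 M⁻¹ h⁻¹)
    free catalyst + target → free catalyst + over-reaction product (k = 3.90 M⁻¹ h⁻¹)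
    free catalyst → spent catalyst B (k = 0.00560 h⁻¹)

The flask's result puts its dose at 0.931, beside my 0.936. In these equations the step to over-reaction product has free catalyst on its left, so I take the dose in proportion to that charge. The neighbouring flask holds 6.3 × 10⁻⁴ M of free catalyst, a quarter of the flask's charge, with its other charges unchanged. Its dose then comes to 0.236, which means a share of 79.0%. That neighbouring flask stands at 83.0% after 15 d, with 81.3% target and 16.6% over-reaction product.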